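**Strategy**

The flavanone is cut at the C2–C1′ bond, not at the O1–C2 bond of the usual chalcone route. The sole stereocentre C2 is made last, on the flat pyranone ring of an achiral, fully decorated chromone, by rhodium/chiral-diene-catalysed asymmetric 1,4-addition of a 2,4-dioxygenated arylboronic acid to the C2=C3–C4=O enone. This exploits C2 being the enone β-carbon and the only stereogenic atom; since no 2′,6′-dioxygenated chalcone ever forms, neither C2 nor the C6-alkenyl/C8-prenyl pattern of the hexasubstituted ring A can scramble. The precursor is 5,7-bis(methoxymethoxy)-6-[(E)-3-methylbut-1-enyl]-8-prenylchromone, built by chelation-directed C6 iodination, C6-blocked O7→C8 Claisen rearrangement and Suzuki coupling.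

Key step: step 10

Remark: the sense of induction of the diene ligand in step 10 is assigned from the accepted model for cyclic enones (aryl to the C2 Re face with the (S,S)-ligand); if the first run shows the opposite sense, the ligand antipode is used with nothing else changed.

**Route**

Step 1
Reactants: 1 5,7-dihydroxy-4H-chromen-4-one; 2 3-chloro-3-methylbut-1-yne
Product: 3 5-hydroxy-7-[(2-methylbut-3-yn-2-yl)oxy]-4H-chromen-4-one
Conditions: K2CO3, KI (cat.), acetone, reflux
Reagents that add atoms: none
Why: Williamson-type O-propargylation with a tertiary propargylic chloride should take place only at the free, more acidic 7-OH, because the 5-OH is locked in a hydrogen bond to C4=O.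

Step 2
Reactants: 3 5-hydroxy-7-[(2-methylbut-3-yn-2-yl)oxy]-4H-chromen-4-one
Product: 4 5-hydroxy-7-[(2-methylbut-3-en-2-yl)oxy]-4H-chromen-4-one
Conditions: H2 (1 atm), Lindlar catalyst, quinoline, EtOAc, rt
Reagents that add atoms: none
Why: Lindlar semihydrogenation should stop at the terminal alkene and leave the conjugated C2=C3 bond of the chromone untouched.

Step 3
Reactants: 4 5-hydroxy-7-[(2-methylbut-3-en-2-yl)oxy]-4H-chromen-4-one
Product: 5 5-hydroxy-6-iodo-7-[(2-methylbut-3-en-2-yl)oxy]-4H-chromen-4-one
Conditions: BnMe3N·ICl2 (1.0 equiv), CaCO3, CH2Cl2/MeOH, rt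
Reagents that add atoms: benzyltrimethylammonium dichloroiodate C[N+](C)(C)Cc1ccccc1.Cl[I-]Cl
Why: Electrophilic aromatic iodination (SEAr) should go ortho to the free chelated 5-OH, at C6, the regiochemistry known for 5-hydroxy-7-alkoxy chromones and flavones, while the inductively deactivated, neopentyl-type vinyl group should react far more slowly than the phenol ring.

Step 4
Reactants: 5 5-hydroxy-6-iodo-7-[(2-methylbut-3-en-2-yl)oxy]-4H-chromen-4-one
Product: 7 5,7-dihydroxy-6-iodo-8-(3-methylbut-2-en-1-yl)-4H-chromen-4-one, via ortho-dienone 6 (not isolated)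
Conditions: N,N-diethylaniline, 130 °C
Reagents that add atoms: none
Why: The aromatic Claisen rearrangement ([3,3]-sigmatropic) of the 1,1-dimethylallyl ether can end only at C8 because C6 is blocked by iodine, the allyl unit arrives inverted as the linear prenyl group, and tautomerisation of dienone 6 restores the arene.

Step 5
Reactants: 7 5,7-dihydroxy-6-iodo-8-(3-methylbut-2-en-1-yl)-4H-chromen-4-one
Product: 8 6-iodo-5,7-bis(methoxymethoxy)-8-(3-methylbut-2-en-1-yl)-4H-chromen-4-one
Conditions: NaH, MOMCl, DMF, 0 °C to rt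
Reagents that add atoms: chloromethyl methyl ether COCCl
Why: Williamson O-alkylation of both phenoxides (NaH is needed for the chelated 5-OH) should give acetal ethers that tolerate the cross-coupling and the basic rhodium step.

Step 6
Reactants: 9 3-methylbut-1-yne
Product: 10 4,4,5,5-tetramethyl-2-[(E)-3-methylbut-1-en-1-yl]-1,3,2-dioxaborolane
Conditions: HBpin, Cp2ZrHCl (10 mol %), Et3N (10 mol %), neat, sealed tube, 60 °C
Reagents that add atoms: pinacolborane CC1(C)OBOC1(C)C
Why: Zirconocene-hydride-catalysed syn-hydroboration of the terminal alkyne should place boron on the terminal carbon and give the (E)-alkenylboronate only.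

Step 7
Reactants: 8 6-iodo-5,7-bis(methoxymethoxy)-8-(3-methylbut-2-en-1-yl)-4H-chromen-4-one; 10 4,4,5,5-tetramethyl-2-[(E)-3-methylbut-1-en-1-yl]-1,3,2-dioxaborolane
Product: 11 5,7-bis(methoxymethoxy)-6-[(E)-3-methylbut-1-en-1-yl]-8-(3-methylbut-2-en-1-yl)-4H-chromen-4-one
Conditions: Pd(dppf)Cl2·CH2Cl2 (5 mol %), K2CO3, 1,4-dioxane/H2O (5:1), 80 °C
Reagents that add atoms: none
Why: Suzuki–Miyaura coupling of the aryl iodide should proceed with retention of the (E)-geometry of the boronate, the bisphosphine catalyst coping with the two ortho acetal ethers and the mild carbonate base sparing the chromone ring.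

Step 8
Reactants: 12 4-bromobenzene-1,3-diol
Product: 13 1-bromo-2,4-bis(methoxymethoxy)benzene
Conditions: MOMCl, i-Pr2NEt, CH2Cl2, 0 °C to rt
Reagents that add atoms: chloromethyl methyl ether COCCl
Why: Williamson-type O-alkylation of both phenols with the reactive α-chloro ether should give the bis-acetal under mild amine-base conditions.

Step 9
Reactants: 13 1-bromo-2,4-bis(methoxymethoxy)benzene
Product: 16 [2,4-bis(methoxymethoxy)phenyl]boronic acid, via aryllithium 14 (not isolated), via lithium aryltriisopropoxyborate 15 (not isolated)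
Conditions: n-BuLi, THF, −78 °C; B(Oi-Pr)3, −78 °C to rt; sat. aq. NH4Cl
Reagents that add atoms: triisopropyl borate CC(C)OB(OC(C)C)OC(C)C; water O; n-butyllithium [Li]CCCC (lithium of 14 and 15 only)
Why: Bromine–lithium exchange fixes the metal at C1 (direct lithiation of the bis-acetal would go between the two oxygens), and borate trapping followed by near-neutral hydrolysis should give the boronic acid with both acetals intact.

Step 10
Reactants: 11 5,7-bis(methoxymethoxy)-6-[(E)-3-methylbut-1-en-1-yl]-8-(3-methylbut-2-en-1-yl)-4H-chromen-4-one; 16 [2,4-bis(methoxymethoxy)phenyl]boronic acid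
Product: 17 (2S)-2-[2,4-bis(methoxymethoxy)phenyl]-5,7-bis(methoxymethoxy)-6-[(E)-3-methylbut-1-en-1-yl]-8-(3-methylbut-2-en-1-yl)-2,3-dihydro-4H-chromen-4-one
Conditions: [RhCl(C2H4)2]2 (2.5 mol %), (S,S)-Ph-bod* [(S,S)-2,5-diphenylbicyclo[2.2.2]octa-2,5-diene] (5.5 mol %), aq. KOH (20 mol %), 16 (3 equiv, in portions), 1,4-dioxane/H2O (10:1), 40 °C
Reagents that add atoms: none
Why: Transmetalation of 16 to the hydroxorhodium(I)–diene complex gives an aryl–rhodium species that binds the C2=C3–C4=O enone of 11 and inserts C2=C3 into the Rh–aryl bond (aryl to C2), and water then protonates the oxa-π-allyl rhodium enolate at C3, releasing 17 and the Rh–OH catalyst. The closest known reaction is the Hayashi–Miyaura rhodium-catalysed asymmetric 1,4-addition of arylboronic acids to cyclic enones, a reaction type established for chromones, 5,7-dioxygenated ones included. No ring is closed; the flat pyranone ring becomes the dihydropyranone of the flavanone while the C2–C1′ bond is made. C2, the only stereocentre, is set by the C2-symmetric chiral diene alone, which shields one enone face so that the aryl group reaches the Re face of C2 (2S), and since the substrate is achiral there is no matching problem. The step needs chemoselectivity for the enone over the 6-styrenyl and 8-prenyl double bonds, expected because unactivated, hindered alkenes do not insert into aryl–rhodium(I) at 40 °C, and it needs the rhodium enolate to be protonated before it can expel the C8a phenoxide (retro-oxa-Michael), which the aqueous medium, low hydroxide loading and low temperature favour. The electron-rich ortho-alkoxy boronic acid is used in excess and added in portions to outrun protodeboronation.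

Step 11
Reactants: 17 (2S)-2-[2,4-bis(methoxymethoxy)phenyl]-5,7-bis(methoxymethoxy)-6-[(E)-3-methylbut-1-en-1-yl]-8-(3-methylbut-2-en-1-yl)-2,3-dihydro-4H-chromen-4-one
Product: 18 (2S)-2-(2,4-dihydroxyphenyl)-5,7-dihydroxy-6-[(E)-3-methylbut-1-en-1-yl]-8-(3-methylbut-2-en-1-yl)-2,3-dihydro-4H-chromen-4-one
Conditions: 3 M aq. HCl/MeOH (1:10), 25–40 °C, monitored; NaHCO3 quench
Reagents that add atoms: none
Why: Acid-catalysed acetal cleavage (transacetalisation to methanol) should remove all four MOM groups, the two vinylogous-ester acetals of ring A first, under dilute acid mild enough to leave the prenyl and styrenyl double bonds and the C2 benzylic ether un-ionised, C2 not being touched by the mechanism.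

**Compound list**

1 | 5,7-dihydroxy-4H-chromen-4-one | O=c1ccoc2cc(O)cc(O)c12 | starting material
2 | 3-chloro-3-methylbut-1-yne | CC(C)(Cl)C#C | starting material
3 | 5-hydroxy-7-[(2-methylbut-3-yn-2-yl)oxy]-4H-chromen-4-one | O=c1ccoc2cc(OC(C)(C)C#C)cc(O)c12 | intermediate
4 | 5-hydroxy-7-[(2-methylbut-3-en-2-yl)oxy]-4H-chromen-4-one | O=c1ccoc2cc(OC(C)(C)C=C)cc(O)c12 | intermediate
5 | 5-hydroxy-6-iodo-7-[(2-methylbut-3-en-2-yl)oxy]-4H-chromen-4-one | O=c1ccoc2cc(OC(C)(C)C=C)c(I)c(O)c12 | intermediate
6 | ortho-dienone, 5-hydroxy-6-iodo-8-(3-methylbut-2-en-1-yl)-4H-chromene-4,7(8H)-dione (not isolated, racemic at C8) | O=C1C(I)=C(O)C2=C(OC=CC2=O)C1CC=C(C)C | intermediate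
7 | 5,7-dihydroxy-6-iodo-8-(3-methylbut-2-en-1-yl)-4H-chromen-4-one | O=c1ccoc2c(CC=C(C)C)c(O)c(I)c(O)c12 | intermediate
8 | 6-iodo-5,7-bis(methoxymethoxy)-8-(3-methylbut-2-en-1-yl)-4H-chromen-4-one | O=c1ccoc2c(CC=C(C)C)c(OCOC)c(I)c(OCOC)c12 | intermediate
9 | 3-methylbut-1-yne | CC(C)C#C | starting material
10 | 4,4,5,5-tetramethyl-2-[(E)-3-methylbut-1-en-1-yl]-1,3,2-dioxaborolane | CC(C)/C=C/B1OC(C)(C)C(C)(C)O1 | intermediate
11 | 5,7-bis(methoxymethoxy)-6-[(E)-3-methylbut-1-en-1-yl]-8-(3-methylbut-2-en-1-yl)-4H-chromen-4-one | O=c1ccoc2c(CC=C(C)C)c(OCOC)c(/C=C/C(C)C)c(OCOC)c12 | intermediate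
12 | 4-bromobenzene-1,3-diol (4-bromoresorcinol) | Oc1ccc(Br)c(O)c1 | starting material
13 | 1-bromo-2,4-bis(methoxymethoxy)benzene | COCOc1ccc(Br)c(OCOC)c1 | intermediate
14 | [2,4-bis(methoxymethoxy)phenyl]lithium (not isolated) | [Li]c1ccc(OCOC)cc1OCOC | intermediate
15 | lithium [2,4-bis(methoxymethoxy)phenyl]tri(propan-2-yloxy)borate (not isolated) | [Li+].CC(C)O[B-](OC(C)C)(OC(C)C)c1ccc(OCOC)cc1OCOC | intermediate
16 | [2,4-bis(methoxymethoxy)phenyl]boronic acid | OB(O)c1ccc(OCOC)cc1OCOC | intermediate
17 | (2S)-2-[2,4-bis(methoxymethoxy)phenyl]-5,7-bis(methoxymethoxy)-6-[(E)-3-methylbut-1-en-1-yl]-8-(3-methylbut-2-en-1-yl)-2,3-dihydro-4H-chromen-4-one | CC(C)=CCc1c(OCOC)c(/C=C/C(C)C)c(OCOC)c2c1O[C@H](c1ccc(OCOC)cc1OCOC)CC2=O | intermediate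
18 | (2S)-2-(2,4-dihydroxyphenyl)-5,7-dihydroxy-6-[(E)-3-methylbut-1-en-1-yl]-8-(3-methylbut-2-en-1-yl)-2,3-dihydro-4H-chromen-4-one | CC(C)=CCc1c(O)c(/C=C/C(C)C)c(O)c2c1O[C@H](c1ccc(O)cc1O)CC2=O | target

**Step count**

Total steps: 11. Longest linear sequence: 8 (steps 1, 2, 3, 4, 5, 7, 10, 11).

**Steps most likely to fail**

1. Step 10 (key step). Insertion of the electron-rich, fully substituted chromone may be slow, so that protodeboronation of the boronic acid outruns the addition. Base-induced ring opening of the rhodium enolate or of the product may also erode the enantiomeric purity. The fallback is a ring-opening and re-closure sequence that keeps the regiochemistry fixed by the chromone; it sets out from 11 and 13 and returns at 17. Chromone 11 is opened with aqueous NaOH in EtOH at reflux (hydroxide addition at C2, retro-Claisen loss of C2 as formate) to 1-[2-hydroxy-4,6-bis(methoxymethoxy)-5-[(E)-3-methylbut-1-en-1-yl]-3-(3-methylbut-2-en-1-yl)phenyl]ethan-1-one F1, whose single free hydroxyl is the former O1. Bromide 13 is converted by bromine–lithium exchange (n-BuLi, THF, −78 °C) and DMF into 2,4-bis(methoxymethoxy)benzaldehyde F2. Claisen–Schmidt condensation of F1 with F2 (KOH, EtOH, rt) gives (E)-3-[2,4-bis(methoxymethoxy)phenyl]-1-[2-hydroxy-4,6-bis(methoxymethoxy)-5-[(E)-3-methylbut-1-en-1-yl]-3-(3-methylbut-2-en-1-yl)phenyl]prop-2-en-1-one F3. Asymmetric intramolecular oxa-Michael addition of F3 under a cinchona-derived bifunctional thiourea (the pseudo-enantiomer that favours 2S, toluene, rt) closes ring C through that one hydroxyl to give 17. The enantiomeric purity is upgraded by chiral-phase chromatography if required.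

2. Step 11. The electron-rich 6-styrenyl double bond may be protonated (ortho-quinone-methide-type cation), leading to methanol addition or cyclisation of a neighbouring phenol, while the two B-ring acetals are still being cleaved. The fallback introduces the acid-sensitive alkene after the acetal cleavage by a base-free coupling; it sets out from 8, 16 and 9 and returns at 18. The rhodium-catalysed addition of step 10 is run on iodochromone 8 with 16 (the hindered aryl iodide should be inert to rhodium(I) at 40 °C) to give (2S)-2-[2,4-bis(methoxymethoxy)phenyl]-6-iodo-5,7-bis(methoxymethoxy)-8-(3-methylbut-2-en-1-yl)-2,3-dihydro-4H-chromen-4-one F4. Acetal cleavage as in step 11, now without the styrene, gives (2S)-2-(2,4-dihydroxyphenyl)-5,7-dihydroxy-6-iodo-8-(3-methylbut-2-en-1-yl)-2,3-dihydro-4H-chromen-4-one F5. Alkyne 9 is converted by palladium-catalysed syn-hydrostannation (Bu3SnH, PdCl2(PPh3)2, THF) into tributyl[(E)-3-methylbut-1-en-1-yl]stannane F6. Stille coupling of F5 with F6 (Pd2(dba)3, AsPh3, DMF, 50 °C) needs no base, so it should not open the flavanone, and gives 18.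

3. Step 3. The iodine electrophile may add across the vinyl group of the tertiary allyl ether, or the acid released may cleave that ether, in competition with ring iodination. The fallback halogenates before the alkene exists; it sets out from 3 and returns at 5. Alkyne 3 is iodinated with BnMe3N·ICl2/CaCO3 (the terminal alkyne is far less nucleophilic than an alkene) to 5-hydroxy-6-iodo-7-[(2-methylbut-3-yn-2-yl)oxy]-4H-chromen-4-one F7. Lindlar semihydrogenation of F7 (quinoline-poisoned, so that the aryl iodide should be retained) gives 5.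

**Further compounds**

F1 | step 10 | 1-[2-hydroxy-4,6-bis(methoxymethoxy)-5-[(E)-3-methylbut-1-en-1-yl]-3-(3-methylbut-2-en-1-yl)phenyl]ethan-1-one | CC(=O)c1c(O)c(CC=C(C)C)c(OCOC)c(/C=C/C(C)C)c1OCOC
F2 | step 10 | 2,4-bis(methoxymethoxy)benzaldehyde | O=Cc1ccc(OCOC)cc1OCOC
F3 | step 10 | (E)-3-[2,4-bis(methoxymethoxy)phenyl]-1-[2-hydroxy-4,6-bis(methoxymethoxy)-5-[(E)-3-methylbut-1-en-1-yl]-3-(3-methylbut-2-en-1-yl)phenyl]prop-2-en-1-one | O=C(/C=C/c1ccc(OCOC)cc1OCOC)c1c(O)c(CC=C(C)C)c(OCOC)c(/C=C/C(C)C)c1OCOC
F4 | step 11 | (2S)-2-[2,4-bis(methoxymethoxy)phenyl]-6-iodo-5,7-bis(methoxymethoxy)-8-(3-methylbut-2-en-1-yl)-2,3-dihydro-4H-chromen-4-one | CC(C)=CCc1c(OCOC)c(I)c(OCOC)c2c1O[C@H](c1ccc(OCOC)cc1OCOC)CC2=O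
F5 | step 11 | (2S)-2-(2,4-dihydroxyphenyl)-5,7-dihydroxy-6-iodo-8-(3-methylbut-2-en-1-yl)-2,3-dihydro-4H-chromen-4-one | CC(C)=CCc1c(O)c(I)c(O)c2c1O[C@H](c1ccc(O)cc1O)CC2=O
F6 | step 11 | tributyl[(E)-3-methylbut-1-en-1-yl]stannane | CCCC[Sn](CCCC)(CCCC)/C=C/C(C)C
F7 | step 3 | 5-hydroxy-6-iodo-7-[(2-methylbut-3-yn-2-yl)oxy]-4H-chromen-4-one | O=c1ccoc2cc(OC(C)(C)C#C)c(I)c(O)c12
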